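The cyclohexane is closed between its quaternary carbon C1 (CH2OH, trienyl chain) and the neighbouring CH, C2 (hydroxypropyl chain). C1 is the α-carbon of a latent β-keto ester (ketone at the carbinol carbon C6, ester for CH2OH) and C2 the γ-carbon of the exocyclic enal: two donor carbons, 1,6-related. They are joined by a manganese-mediated oxidative radical 6-endo cyclisation of an 8-phenylmenthyl β-keto ester onto an alkoxydiene. The diene is part of a temporary cycloheptadiene, whose later C–C cleavage releases the Z-enal and the hydroxypropyl chain. One operation makes the ring, both stereocentres and the tetrasubstituted enone.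

Key step: step 10

Abbreviations: "8-phenylmenthyl" is the 5-methyl-2-(2-phenylpropan-2-yl)cyclohexyl group (2-substituent trans and 5-methyl cis to oxygen); "homofarnesyl" is the (3E,7E)-4,8,12-trimethyltrideca-3,7,11-trien-1-yl group; ring B is the six-membered ring of the target, ring T the temporary seven-membered ring.

The route is written for the hand of the 8-phenylmenthyl ester whose phenyl ring shields the radical face that would lead to the wrong enantiomer, so that 20 is (4R,4aR).

Step 1
Reactants: 1 cycloheptane-1,3-dione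
Product: 2 2-methylcycloheptane-1,3-dione
Conditions: MeI, 5 M aq. NaOH, 1,4-dioxane, 65 °C
Reagents that add atoms: iodomethane, CI
Why: Enolate C-alkylation: the CH2 flanked by both carbonyl groups is by far the most acidic site and its enolate is methylated at carbon in aqueous medium.

Step 2
Reactants: 2 2-methylcycloheptane-1,3-dione
Product: 3 2-methyl-3-(2-methylpropoxy)cyclohept-2-en-1-one
Conditions: iBuOH, TsOH·H2O (cat.), toluene, reflux, Dean–Stark trap
Reagents that add atoms: 2-methylpropan-1-ol, CC(C)CO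
Why: Acid-catalysed enol etherification (vinylogous ester formation) driven by azeotropic removal of water; the two carbonyl groups of 2 are equivalent, so a single enol ether forms.

Step 3
Reactants: 3 2-methyl-3-(2-methylpropoxy)cyclohept-2-en-1-one
Product: 5 3-methyl-4-(2-methylpropoxy)cyclohepta-1,3-dien-2-yl trifluoromethanesulfonate, via lithium dienolate 4 (not isolated)
Conditions: LiN(iPr)2, THF, –78 °C; then PhNTf2, –78 → 0 °C
Reagents that add atoms: N-phenylbis(trifluoromethanesulfonimide), O=S(=O)(N(c1ccccc1)S(=O)(=O)C(F)(F)F)C(F)(F)F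
Why: Kinetic enolisation of a vinylogous ester takes place at the α'-CH2, and O-sulfonylation of the cross-conjugated enolate (enol triflate formation) fixes the new double bond towards the carbon that becomes C2 of the target ring.

Step 4
Reactants: 5 3-methyl-4-(2-methylpropoxy)cyclohepta-1,3-dien-2-yl trifluoromethanesulfonate; 6 ethyl 3-iodopropanoate
Product: 8 ethyl 3-[3-methyl-4-(2-methylpropoxy)cyclohepta-1,3-dien-2-yl]propanoate, via alkylzinc iodide 7 (not isolated)
Conditions: 6, Zn dust, LiCl, THF, 40 °C; then 5, Pd(PPh3)4 (5 mol %), THF–NMP, 50 °C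
Reagents that add atoms: none
Why: Negishi cross-coupling of the alkenyl triflate with the ester-bearing alkylzinc iodide (zinc insertion into 6) forms the sp2–sp3 bond under neutral conditions that leave the dienol ether and the diene positions untouched.

Step 5
Reactants: 8 ethyl 3-[3-methyl-4-(2-methylpropoxy)cyclohepta-1,3-dien-2-yl]propanoate
Product: 9 N-methoxy-N-methyl-3-[3-methyl-4-(2-methylpropoxy)cyclohepta-1,3-dien-2-yl]propanamide
Conditions: MeNH(OMe)·HCl, iPrMgCl, THF, –20 → 0 °C
Reagents that add atoms: N,O-dimethylhydroxylamine hydrochloride, CNOC.Cl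
Why: Aminolysis of the ester by the chloromagnesium amide of N,O-dimethylhydroxylamine gives the Weinreb amide, and the basic medium is compatible with the acid-labile dienol ether.

Step 6
Reactants: 10 (2E,6E)-farnesyl bromide [(2E,6E)-1-bromo-3,7,11-trimethyldodeca-2,6,10-triene]; 11 3-chloropropan-1-ol
Product: 13 (5E,9E)-6,10,14-trimethylpentadeca-5,9,13-trien-1-ol, via bis-magnesium reagent 12 (not isolated)
Conditions: 11, iPrMgCl, THF, –20 °C; Mg turnings, reflux; then 10, Li2CuCl4 (3 mol %), THF, –78 → 0 °C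
Reagents that add atoms: none
Why: Copper-catalysed Grignard cross-coupling (Kochi type) of a primary allylic bromide proceeds by SN2 attack at the CH2Br carbon, so the three-carbon alkoxide reagent is attached without allylic transposition and with retention of the 2E alkene.

Step 7
Reactants: 13 (5E,9E)-6,10,14-trimethylpentadeca-5,9,13-trien-1-ol
Product: 14 (5E,9E)-6,10,14-trimethylpentadeca-5,9,13-trienoic acid
Conditions: TEMPO (20 mol %), PhI(OAc)2 (2.2 equiv), MeCN–H2O 1:1, 23 °C
Reagents that add atoms: water, O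
Why: Oxoammonium (TEMPO) oxidation with PhI(OAc)2 in the presence of water carries the primary alcohol through the aldehyde hydrate to the acid and does not touch trisubstituted alkenes.

Step 8
Reactants: 14 (5E,9E)-6,10,14-trimethylpentadeca-5,9,13-trienoic acid; 15 8-phenylmenthol [5-methyl-2-(2-phenylpropan-2-yl)cyclohexan-1-ol, the enantiomer that delivers (4R,4aR)-20 in step 10]
Product: 16 8-phenylmenthyl (5E,9E)-6,10,14-trimethylpentadeca-5,9,13-trienoate
Conditions: DCC, DMAP, CH2Cl2, 0 → 23 °C
Reagents that add atoms: none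
Why: Steglich esterification: DMAP transfers the acyl group from the O-acylisourea to the hindered secondary alcohol of the auxiliary.

Step 9
Reactants: 16 8-phenylmenthyl (5E,9E)-6,10,14-trimethylpentadeca-5,9,13-trienoate; 9 N-methoxy-N-methyl-3-[3-methyl-4-(2-methylpropoxy)cyclohepta-1,3-dien-2-yl]propanamide
Product: 18 8-phenylmenthyl (5E,9E)-6,10,14-trimethyl-2-{3-[3-methyl-4-(2-methylpropoxy)cyclohepta-1,3-dien-2-yl]propanoyl}pentadeca-5,9,13-trienoate (both C2 epimers), via lithium enolate 17 (not isolated)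
Conditions: 16, LiN(iPr)2, THF, –78 °C; then 9, –78 → –20 °C; pH 7 phosphate buffer
Reagents that add atoms: none
Why: Claisen-type acylation of the ester enolate by the Weinreb amide stops at the chelated tetrahedral adduct, so neither proton transfer nor double addition interferes; the epimeric α-carbon is irrelevant because it becomes the radical carbon.

Step 10
Reactants: 18 8-phenylmenthyl (5E,9E)-6,10,14-trimethyl-2-{3-[3-methyl-4-(2-methylpropoxy)cyclohepta-1,3-dien-2-yl]propanoyl}pentadeca-5,9,13-trienoate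
Product: 20 8-phenylmenthyl (4R,4aR)-4-homofarnesyl-9-methyl-3,8-dioxo-2,3,4,4a,5,6,7,8-octahydro-1H-benzo[7]annulene-4-carboxylate (ester cis to C5 and trans to H-4a), via mixed ketal 19 (not isolated)
Conditions: Mn(OAc)3·2H2O (2.3 equiv), KOAc (2 equiv), degassed EtOH, 25–40 °C; then 0.5 M aq. HCl–THF, 0 °C
Reagents that add atoms: water, O
Why: Mn(OAc)3 enolises the 2-alkyl-3-oxo ester and oxidises it to the electrophilic α-radical (target C1, C4 of 20), which adds to the unsubstituted terminus of the electron-rich 1-alkoxy-1,3-diene (target C2, C4a of 20); the resulting 1-alkoxyallyl radical is oxidised by a second equivalent of trivalent manganese to an oxocarbenium ion, which ethanol traps as ketal 19 and the work-up hydrolyses to the enone. The closest known reaction types are the Mn(OAc)3 oxidative free-radical cyclisation of unsaturated 2-alkyl-3-oxo esters and the oxidative addition of 1,3-dicarbonyl radicals to enol and dienol ethers. Ring B closes in the 6-endo-trig mode, because the 5-exo position is the fully substituted diene carbon and 6-endo attack gives the oxygen-stabilised allyl radical. Both stereocentres arise in one chair-like transition state: the cis alkene of ring T holds the C4a–C5 bond equatorial and the ester on the planar radical carbon takes the axial position (anti to the ketone oxygen), so ester and C5 end up cis, while the phenyl ring of the auxiliary covers one face of the radical and fixes the absolute sense, any minor diastereomer being separable by chromatography. The step needs site selectivity for the diene terminus over the methyl-bearing diene carbon and over the chain alkenes; this is secured by the hindrance and weaker radical stabilisation at the former and by the 4-exo or 5-endo closure that the nearest chain alkene would require. The Z geometry of the later enal is locked here, since the carbonyl carbon C8 and C4a are held cis on the ring T alkene.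

Step 11
Reactants: 20 8-phenylmenthyl (4R,4aR)-4-homofarnesyl-9-methyl-3,8-dioxo-2,3,4,4a,5,6,7,8-octahydro-1H-benzo[7]annulene-4-carboxylate
Product: 21 8-phenylmenthyl (3S,4R,4aR)-3-hydroxy-4-homofarnesyl-3,9-dimethyl-8-oxo-2,3,4,4a,5,6,7,8-octahydro-1H-benzo[7]annulene-4-carboxylate (OH cis to the ester)
Conditions: MeMgBr (1.3 equiv), CH2Cl2–Et2O, –78 °C; NH4Cl
Reagents that add atoms: methylmagnesium bromide, C[Mg]Br
Why: Grignard 1,2-addition occurs at the saturated ketone, activated by the α-ester, faster than at the tetrasubstituted conjugated ketone, and the methyl group enters axially anti to the axial ester (Felkin–Anh sense, the C4a–C5 bond being equatorial), which puts OH cis to the ester and gives 3S.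

Step 12
Reactants: 21 8-phenylmenthyl (3S,4R,4aR)-3-hydroxy-4-homofarnesyl-3,9-dimethyl-8-oxo-2,3,4,4a,5,6,7,8-octahydro-1H-benzo[7]annulene-4-carboxylate
Product: 23 8-phenylmenthyl (3S,4R,4aR)-3,7-dihydroxy-4-homofarnesyl-3,9-dimethyl-8-oxo-2,3,4,4a,5,6,7,8-octahydro-1H-benzo[7]annulene-4-carboxylate (C7 epimers), via disodium alkoxide dienolate 22 (not isolated)
Conditions: NaN(SiMe3)2 (2.3 equiv), THF, –78 °C; then 3-phenyl-2-(phenylsulfonyl)oxaziridine, –78 °C; NH4Cl
Reagents that add atoms: 3-phenyl-2-(phenylsulfonyl)oxaziridine, O=S(=O)(N1OC1c1ccccc1)c1ccccc1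
Why: Davis enolate oxidation: after the alkoxide, the amide base removes the kinetically most accessible α'-proton of the enone (C7), and the sodium enolate is hydroxylated by the N-sulfonyloxaziridine, which is inert to the chain alkenes; the new carbinol centre is lost in step 13.

Step 13
Reactants: 23 8-phenylmenthyl (3S,4R,4aR)-3,7-dihydroxy-4-homofarnesyl-3,9-dimethyl-8-oxo-2,3,4,4a,5,6,7,8-octahydro-1H-benzo[7]annulene-4-carboxylate
Product: 24 8-phenylmenthyl (1R,2S,5Z,6R)-2-hydroxy-1-homofarnesyl-5-(1-methoxy-1-oxopropan-2-ylidene)-2-methyl-6-(3-oxopropyl)cyclohexane-1-carboxylate (CO2Me cis to C6)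
Conditions: Pb(OAc)4 (1.2 equiv), MeOH–benzene 1:1, 0 °C
Reagents that add atoms: methanol, CO
Why: Criegee-type α-ketol cleavage: in methanol Pb(OAc)4 cleaves the C7–C8 bond to an aldehyde and a methyl ester, opening ring T, and because C8 and C4a were cis on the ring alkene the enoate is formed as the Z isomer only.

Step 14
Reactants: 24 8-phenylmenthyl (1R,2S,5Z,6R)-2-hydroxy-1-homofarnesyl-5-(1-methoxy-1-oxopropan-2-ylidene)-2-methyl-6-(3-oxopropyl)cyclohexane-1-carboxylate
Product: 25 (2Z)-2-[(2R,3S,4S)-4-hydroxy-3-(hydroxymethyl)-2-(3-hydroxypropyl)-4-methyl-3-homofarnesylcyclohexylidene]propan-1-ol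
Conditions: LiAlH4 (excess), THF, 0 → 50 °C; aqueous work-up
Reagents that add atoms: none
Why: LiAlH4 reduction converts the aldehyde, the conjugated methyl ester (1,2-reduction) and the neopentyl-type auxiliary ester into three primary alcohols and releases the auxiliary 15 for recovery, without affecting any stereocentre.

Step 15
Reactants: 25 (2Z)-2-[(2R,3S,4S)-4-hydroxy-3-(hydroxymethyl)-2-(3-hydroxypropyl)-4-methyl-3-homofarnesylcyclohexylidene]propan-1-ol
Product: 26 (2Z)-2-[(2R,3S,4S)-4-hydroxy-3-(hydroxymethyl)-2-(3-hydroxypropyl)-4-methyl-3-[(3E,7E)-4,8,12-trimethyltrideca-3,7,11-trien-1-yl]cyclohexylidene]propanal (CNP0284886.1)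
Conditions: activated MnO2 (20 equiv), CH2Cl2, 23 °C
Reagents that add atoms: none
Why: MnO2 oxidises allylic alcohols selectively, so only the CH2OH on the tetrasubstituted alkene becomes the aldehyde, and the alkene geometry (Z) is retained.

Compound list

1 | cycloheptane-1,3-dione | O=C1CCCCC(=O)C1 | starting material
2 | 2-methylcycloheptane-1,3-dione | CC1C(=O)CCCCC1=O | intermediate
3 | 2-methyl-3-(2-methylpropoxy)cyclohept-2-en-1-one | CC1=C(OCC(C)C)CCCCC1=O | intermediate
4 | lithium cross-conjugated dienolate of 3 (O–C1=C7, C2=C3 retained) | CC1=C(OCC(C)C)CCCC=C1O[Li] | intermediate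
5 | 3-methyl-4-(2-methylpropoxy)cyclohepta-1,3-dien-2-yl trifluoromethanesulfonate | CC1=C(OCC(C)C)CCCC=C1OS(=O)(=O)C(F)(F)F | intermediate
6 | ethyl 3-iodopropanoate | CCOC(=O)CCI | starting material
7 | (3-ethoxy-3-oxopropyl)zinc iodide | CCOC(=O)CC[Zn]I | intermediate
8 | ethyl 3-[3-methyl-4-(2-methylpropoxy)cyclohepta-1,3-dien-2-yl]propanoate | CCOC(=O)CCC1=CCCCC(OCC(C)C)=C1C | intermediate
9 | N-methoxy-N-methyl-3-[3-methyl-4-(2-methylpropoxy)cyclohepta-1,3-dien-2-yl]propanamide | CON(C)C(=O)CCC1=CCCCC(OCC(C)C)=C1C | intermediate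
10 | (2E,6E)-farnesyl bromide | CC(C)=CCC/C(C)=C/CC/C(C)=C/CBr | starting material
11 | 3-chloropropan-1-ol | OCCCCl | starting material
12 | chloromagnesium 3-(chloromagnesio)propan-1-olate | Cl[Mg]OCCC[Mg]Cl | intermediate
13 | (5E,9E)-6,10,14-trimethylpentadeca-5,9,13-trien-1-ol | CC(C)=CCC/C(C)=C/CC/C(C)=C/CCCCO | intermediate
14 | (5E,9E)-6,10,14-trimethylpentadeca-5,9,13-trienoic acid | CC(C)=CCC/C(C)=C/CC/C(C)=C/CCCC(=O)O | intermediate
15 | 8-phenylmenthol, 5-methyl-2-(2-phenylpropan-2-yl)cyclohexan-1-ol (one enantiomer; auxiliary stereochemistry not shown here or in its derivatives) | OC1CC(C)CCC1C(C)(C)c1ccccc1 | starting material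
16 | 8-phenylmenthyl (5E,9E)-6,10,14-trimethylpentadeca-5,9,13-trienoate | CC(C)=CCC/C(C)=C/CC/C(C)=C/CCCC(=O)OC1CC(C)CCC1C(C)(C)c1ccccc1 | intermediate
17 | lithium enolate of 16 | CC(C)=CCC/C(C)=C/CC/C(C)=C/CCC=C(O[Li])OC1CC(C)CCC1C(C)(C)c1ccccc1 | intermediate
18 | 8-phenylmenthyl (5E,9E)-6,10,14-trimethyl-2-{3-[3-methyl-4-(2-methylpropoxy)cyclohepta-1,3-dien-2-yl]propanoyl}pentadeca-5,9,13-trienoate, both C2 epimers | CC(C)=CCC/C(C)=C/CC/C(C)=C/CCC(C(=O)CCC1=CCCCC(OCC(C)C)=C1C)C(=O)OC1CC(C)CCC1C(C)(C)c1ccccc1 | intermediate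
19 | 8-ethoxy-8-(2-methylpropoxy) ketal of 20, (4R,4aR) | CC(C)=CCC/C(C)=C/CC/C(C)=C/CC[C@@]1(C(=O)OC3CC(C)CCC3C(C)(C)c3ccccc3)[C@@H]2CCCC(OCC)(OCC(C)C)C(C)=C2CCC1=O | intermediate
20 | 8-phenylmenthyl (4R,4aR)-4-homofarnesyl-9-methyl-3,8-dioxo-2,3,4,4a,5,6,7,8-octahydro-1H-benzo[7]annulene-4-carboxylate | CC(C)=CCC/C(C)=C/CC/C(C)=C/CC[C@@]1(C(=O)OC3CC(C)CCC3C(C)(C)c3ccccc3)[C@@H]2CCCC(=O)C(C)=C2CCC1=O | intermediate
21 | 8-phenylmenthyl (3S,4R,4aR)-3-hydroxy-4-homofarnesyl-3,9-dimethyl-8-oxo-2,3,4,4a,5,6,7,8-octahydro-1H-benzo[7]annulene-4-carboxylate | CC(C)=CCC/C(C)=C/CC/C(C)=C/CC[C@@]1(C(=O)OC3CC(C)CCC3C(C)(C)c3ccccc3)[C@@H]2CCCC(=O)C(C)=C2CC[C@]1(C)O | intermediate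
22 | disodium 3-alkoxide 7,8-dienolate of 21 | CC(C)=CCC/C(C)=C/CC/C(C)=C/CC[C@@]1(C(=O)OC3CC(C)CCC3C(C)(C)c3ccccc3)[C@@H]2CCC=C(O[Na])C(C)=C2CC[C@]1(C)O[Na] | intermediate
23 | 8-phenylmenthyl (3S,4R,4aR)-3,7-dihydroxy-4-homofarnesyl-3,9-dimethyl-8-oxo-2,3,4,4a,5,6,7,8-octahydro-1H-benzo[7]annulene-4-carboxylate, C7 epimers | CC(C)=CCC/C(C)=C/CC/C(C)=C/CC[C@@]1(C(=O)OC3CC(C)CCC3C(C)(C)c3ccccc3)[C@@H]2CCC(O)C(=O)C(C)=C2CC[C@]1(C)O | intermediate
24 | 8-phenylmenthyl (1R,2S,5Z,6R)-2-hydroxy-1-homofarnesyl-5-(1-methoxy-1-oxopropan-2-ylidene)-2-methyl-6-(3-oxopropyl)cyclohexane-1-carboxylate | CC(C)=CCC/C(C)=C/CC/C(C)=C/CC[C@@]1(C(=O)OC2CC(C)CCC2C(C)(C)c2ccccc2)[C@H](CCC=O)/C(=C(/C)C(=O)OC)CC[C@]1(C)O | intermediate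
25 | (2Z)-2-[(2R,3S,4S)-4-hydroxy-3-(hydroxymethyl)-2-(3-hydroxypropyl)-4-methyl-3-homofarnesylcyclohexylidene]propan-1-ol | CC(C)=CCC/C(C)=C/CC/C(C)=C/CC[C@@]1(CO)[C@H](CCCO)/C(=C(/C)CO)CC[C@]1(C)O | intermediate
26 | (2Z)-2-[(2R,3S,4S)-4-hydroxy-3-(hydroxymethyl)-2-(3-hydroxypropyl)-4-methyl-3-[(3E,7E)-4,8,12-trimethyltrideca-3,7,11-trien-1-yl]cyclohexylidene]propanal | CC(C)=CCC/C(C)=C/CC/C(C)=C/CC[C@@]1(CO)[C@H](CCCO)/C(=C(/C)C=O)CC[C@]1(C)O | target

Total step count: 15. Longest linear sequence: 12 steps (steps 1–5 and 9–15); steps 6–8 form the side branch.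

Steps most likely to fail

Step 10. The dienol ether may be hydrolysed by the acetic acid that the oxidant liberates before the radical forms; the alkoxyallyl cation may lose a γ-proton, which would erase the C4a centre; or the auxiliary may discriminate the two radical faces insufficiently. The fallback replaces the radical closure by a two-electron closure after polarity reversal at the diene terminus. It sets out from 18: N-bromosuccinimide (CH2Cl2, –78 °C, then aqueous NaHCO3) attacks the diene terminus and, with loss of isobutanol, gives the γ-bromo enone 8-phenylmenthyl (5E,9E)-2-[3-(7-bromo-2-methyl-3-oxocyclohept-1-en-1-yl)propanoyl]-6,10,14-trimethylpentadeca-5,9,13-trienoate F1. Cs2CO3 with Bu4NBr in MeCN then closes the same bond by intramolecular C-alkylation (6-exo-tet) of the β-keto ester enolate at the allylic bromide, which epimerises by bromide exchange. The diastereomers are separated with the help of the auxiliary, and the sequence comes back to the route at 20.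

Step 11. The Grignard reagent may also add to the enone carbonyl, or approach from the ester face. The fallback keeps the enone carbonyl masked. It sets out from 19, which is isolated instead of hydrolysed (cyclisation with anhydrous Mn(OAc)3 in EtOH containing HC(OEt)3, no acid work-up). MeMgBr then has only one ketone to attack and gives the tertiary alcohol 8-phenylmenthyl (3S,4R,4aR)-8-ethoxy-3-hydroxy-4-homofarnesyl-3,9-dimethyl-8-(2-methylpropoxy)-2,3,4,4a,5,6,7,8-octahydro-1H-benzo[7]annulene-4-carboxylate F2. Dilute aqueous HCl in THF unmasks the enone, and the sequence comes back to the route at 21.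

Step 12. The tertiary alkoxide may undergo retro-aldol fragmentation under the strongly basic conditions, or the enolate may equilibrate towards the γ-position with loss of the C4a centre. The fallback avoids strong base. It sets out from 21: Mn(OAc)3 in refluxing benzene acetoxylates the α'-position of the enone through the manganese enolate and gives 8-phenylmenthyl (3S,4R,4aR)-7-acetoxy-3-hydroxy-4-homofarnesyl-3,9-dimethyl-8-oxo-2,3,4,4a,5,6,7,8-octahydro-1H-benzo[7]annulene-4-carboxylate F3. K2CO3 in MeOH at 0 °C removes the acetyl group, and the sequence comes back to the route at 23.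

Further compounds

F1 | step 10 | 8-phenylmenthyl (5E,9E)-2-[3-(7-bromo-2-methyl-3-oxocyclohept-1-en-1-yl)propanoyl]-6,10,14-trimethylpentadeca-5,9,13-trienoate | CC(C)=CCC/C(C)=C/CC/C(C)=C/CCC(C(=O)CCC1=C(C)C(=O)CCCC1Br)C(=O)OC1CC(C)CCC1C(C)(C)c1ccccc1
F2 | step 11 | 8-phenylmenthyl (3S,4R,4aR)-8-ethoxy-3-hydroxy-4-homofarnesyl-3,9-dimethyl-8-(2-methylpropoxy)-2,3,4,4a,5,6,7,8-octahydro-1H-benzo[7]annulene-4-carboxylate | CC(C)=CCC/C(C)=C/CC/C(C)=C/CC[C@@]1(C(=O)OC3CC(C)CCC3C(C)(C)c3ccccc3)[C@@H]2CCCC(OCC)(OCC(C)C)C(C)=C2CC[C@]1(C)O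
F3 | step 12 | 8-phenylmenthyl (3S,4R,4aR)-7-acetoxy-3-hydroxy-4-homofarnesyl-3,9-dimethyl-8-oxo-2,3,4,4a,5,6,7,8-octahydro-1H-benzo[7]annulene-4-carboxylate | CC(C)=CCC/C(C)=C/CC/C(C)=C/CC[C@@]1(C(=O)OC3CC(C)CCC3C(C)(C)c3ccccc3)[C@@H]2CCC(OC(C)=O)C(=O)C(C)=C2CC[C@]1(C)O
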